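**Retrosynthetic overview**
- The target comes from its tetra-MOM ether by acid removal of four MOM groups; the aryl methyl ether stays.
- Ring C is made by ring contraction of a seven-membered 2-aryl-1,3-benzodioxepin-5-one (cyclic acetal). The acetal carbon shifts from oxygen to the neighbouring carbon (a 1,2-shift), which forms C2–C3 and sets both stereocentres.
- The cyclic acetal comes from a ring A 2-hydroxyacetyl phenol and a ring B aldehyde.
- Ring A piece: resorcinol, MOM protection, C2 lithiation/prenylation, iridium C–H borylation/oxidation (third oxygen; the symmetric phenol fixes the 6-prenyl pattern), ortho-formylation, carbene-catalysed hydroxymethylation.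
- Ring B piece: catechol, MOM protection, ortho-lithiation/oxidation/methylation, iridium C–H borylation, one-carbon boronate homologation to the aldehyde. Rings A and B are bought as benzene rings; the seven-membered ring is built first and then contracted to ring C.

The phosphoric acid in step 11 is used as the enantiomer that gives the (2R,3R) product; the sense of induction is to be established on the first run.

Step 1
Reactants: 1 resorcinol
Product: 2 1,3-bis(methoxymethoxy)benzene
Conditions: NaH, MOMCl, DMF, 0 °C → 23 °C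
Reagents that add atoms: chloromethyl methyl ether (MOMCl), COCCl
Why: Williamson-type O-alkylation of the bis-phenoxide gives the bis-MOM ether, which survives the organolithium, iridium and basic steps that follow and directs lithiation to C2.

Step 2
Reactants: 2 1,3-bis(methoxymethoxy)benzene; 3 prenyl bromide
Product: 5 1,3-bis(methoxymethoxy)-2-(3-methylbut-2-en-1-yl)benzene, via aryllithium 4 (not isolated)
Conditions: n-BuLi, THF, 0 °C → 23 °C; CuI (10 mol %), then 3, −78 °C → 23 °C
Reagents that add atoms: none
Why: Directed ortho-metalation removes the C2 proton flanked by both MOM ethers, and copper-catalysed SN2 allylation of the aryllithium gives the linear prenyl group.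

Step 3
Reactants: 5 1,3-bis(methoxymethoxy)-2-(3-methylbut-2-en-1-yl)benzene
Product: 7 3,5-bis(methoxymethoxy)-4-(3-methylbut-2-en-1-yl)phenol, via arylboronate 6 (not isolated)
Conditions: [Ir(OMe)(cod)]2 (1.5 mol %), 4,4'-di-tert-butyl-2,2'-bipyridine (3 mol %), B2pin2 (1.0 equiv), THF, 60 °C; then aq NaOH, 30% H2O2, 0 °C → 23 °C
Reagents that add atoms: hydrogen peroxide, OO
Why: Sterically controlled iridium-catalysed C–H borylation occurs only at C5, the one ring C–H without an ortho substituent, and peroxide oxidation of the C–B bond gives a symmetric phenol whose two ortho positions are equivalent, so the prenyl group must end up at C6 of the flavonoid.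

Step 4
Reactants: 7 3,5-bis(methoxymethoxy)-4-(3-methylbut-2-en-1-yl)phenol
Product: 8 6-hydroxy-2,4-bis(methoxymethoxy)-3-(3-methylbut-2-en-1-yl)benzaldehyde
Conditions: MgCl2, Et3N, paraformaldehyde, MeCN, reflux
Reagents that add atoms: paraformaldehyde (formaldehyde units), C=O
Why: Magnesium-mediated ortho-formylation (Casnati–Skattebøl type): the magnesium phenoxide delivers formaldehyde to the ortho carbon and a second formaldehyde accepts hydride; the para position is blocked and both ortho positions are the same.

Step 5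
Reactants: 8 6-hydroxy-2,4-bis(methoxymethoxy)-3-(3-methylbut-2-en-1-yl)benzaldehyde
Product: 9 2-hydroxy-1-[6-hydroxy-2,4-bis(methoxymethoxy)-3-(3-methylbut-2-en-1-yl)phenyl]ethan-1-one
Conditions: 3-benzyl-5-(2-hydroxyethyl)-4-methylthiazolium chloride (10 mol %), i-Pr2NEt (20 mol %), paraformaldehyde, THF, 60 °C
Reagents that add atoms: paraformaldehyde (formaldehyde units), C=O
Why: Carbene-catalysed hydroxymethylation (crossed benzoin reaction with formaldehyde): the Breslow intermediate of the aryl aldehyde adds to formaldehyde to give the α-hydroxymethyl ketone without touching the MOM ethers or the alkene.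

Step 6
Reactants: 10 catechol
Product: 11 1,2-bis(methoxymethoxy)benzene
Conditions: NaH, MOMCl, DMF, 0 °C → 23 °C
Reagents that add atoms: chloromethyl methyl ether (MOMCl), COCCl
Why: Williamson-type O-alkylation protects both phenols as MOM ethers, which then direct the ortho-lithiation of step 7.

Step 7
Reactants: 11 1,2-bis(methoxymethoxy)benzene
Product: 15 1-methoxy-2,3-bis(methoxymethoxy)benzene, via aryllithium 12 (not isolated), via dimethyl arylboronate 13 (not isolated), via sodium phenolate 14 (not isolated)
Conditions: n-BuLi, THF, 0 °C; B(OMe)3, −78 °C → 23 °C; aq NaOH, 30% H2O2 (1.05 equiv), 0 °C → 23 °C; then Me2SO4, 23 °C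
Reagents that add atoms: hydrogen peroxide, OO; dimethyl sulfate, COS(=O)(=O)OC
Why: Directed ortho-metalation next to a MOM ether, borate trapping, oxidation of the C–B bond and O-methylation of the phenoxide in the same basic medium install the third oxygen as the future 3'-methoxy group.

Step 8
Reactants: 15 1-methoxy-2,3-bis(methoxymethoxy)benzene
Product: 16 2-[3-methoxy-4,5-bis(methoxymethoxy)phenyl]-4,4,5,5-tetramethyl-1,3,2-dioxaborolane
Conditions: [Ir(OMe)(cod)]2 (1.5 mol %), 4,4'-di-tert-butyl-2,2'-bipyridine (3 mol %), B2pin2 (1.0 equiv), THF, 80 °C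
Reagents that add atoms: bis(pinacolato)diboron, CC1(C)OB(OC1(C)C)B1OC(C)(C)C(C)(C)O1
Why: Iridium-catalysed C–H borylation of the 1,2,3-trioxygenated ring is sterically confined to C5, para to the middle oxygen, which is the carbon that must carry C2 of the flavonoid.

Step 9
Reactants: 16 2-[3-methoxy-4,5-bis(methoxymethoxy)phenyl]-4,4,5,5-tetramethyl-1,3,2-dioxaborolane
Product: 18 3-methoxy-4,5-bis(methoxymethoxy)benzaldehyde, via α-chloroboronate 17 (not isolated)
Conditions: CH2Cl2, n-BuLi, THF, −100 °C; add 16, −100 °C → 23 °C; then aq NaOH (2 equiv), 30% H2O2 (1.1 equiv), 0 °C, 15 min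
Reagents that add atoms: dichloromethane, ClCCl; hydrogen peroxide, OO
Why: Matteson homologation: dichloromethyllithium forms the boronate complex, the aryl group migrates from boron to carbon with loss of chloride, and oxidation of the α-chloroboronate releases the aldehyde.

Step 10
Reactants: 9 2-hydroxy-1-[6-hydroxy-2,4-bis(methoxymethoxy)-3-(3-methylbut-2-en-1-yl)phenyl]ethan-1-one; 18 3-methoxy-4,5-bis(methoxymethoxy)benzaldehyde
Product: 19 racemic 2-[3-methoxy-4,5-bis(methoxymethoxy)phenyl]-6,8-bis(methoxymethoxy)-7-(3-methylbut-2-en-1-yl)-1,3-benzodioxepin-5(4H)-one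
Conditions: pyridinium p-toluenesulfonate (5 mol %), MgSO4, CH2Cl2, 23 °C; filtration through basic alumina
Reagents that add atoms: none
Why: Acid-catalysed dehydrative acetalisation joins the primary alcohol and the phenol of 9 through the aldehyde carbon into a seven-membered mixed acetal; its stereocentre is formed racemic and is erased and reset in step 11.

Step 11
Reactants: 19 racemic 2-[3-methoxy-4,5-bis(methoxymethoxy)phenyl]-6,8-bis(methoxymethoxy)-7-(3-methylbut-2-en-1-yl)-1,3-benzodioxepin-5(4H)-one
Product: 20 (2R,3R)-3-hydroxy-2-[3-methoxy-4,5-bis(methoxymethoxy)phenyl]-5,7-bis(methoxymethoxy)-6-(3-methylbut-2-en-1-yl)-2,3-dihydro-4H-chromen-4-one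
Conditions: TRIP [3,3'-bis(2,4,6-triisopropylphenyl)-1,1'-binaphthyl-2,2'-diyl hydrogen phosphate] (10 mol %, the antipode that furnishes (2R,3R)-20), toluene (0.02 M), 40 °C
Reagents that add atoms: none
Why: Proposed new method: an enantioselective ring contraction by 1,2-shift of the acetal carbon C2 from O3 to C4 of the dioxepinone, in which the chiral acid protonates the more basic alkyl acetal oxygen O3 and ionises C2–O3 to an oxocarbenium ion stabilised by the aryl ether oxygen and the para-alkoxyphenyl group (ionisation of the other C–O bond is reversible and unproductive), and the tethered Z-enediol of the freed α-hydroxy ketone, hydrogen-bonded to the chiral phosphate, closes the six-membered ring through a chair transition state with aryl and hydroxyl equatorial, so that the ion pair sets C2 (R) and the chair sets C3 (R) trans, which is also the thermodynamic C3 epimer; the closest known reactions are Lewis-acid ring contractions of cyclic enol acetals with oxygen-to-carbon shift (Petasis–Ferrier type) and chiral phosphoric acid-catalysed enol additions to oxocarbenium ions.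

Step 12
Reactants: 20 (2R,3R)-3-hydroxy-2-[3-methoxy-4,5-bis(methoxymethoxy)phenyl]-5,7-bis(methoxymethoxy)-6-(3-methylbut-2-en-1-yl)-2,3-dihydro-4H-chromen-4-one
Product: 21 (2R,3R)-2-(3,4-dihydroxy-5-methoxyphenyl)-3,5,7-trihydroxy-6-(3-methylbut-2-en-1-yl)-2,3-dihydro-4H-chromen-4-one
Conditions: 3 M HCl, MeOH, 23 → 40 °C
Reagents that add atoms: none
Why: Acid-catalysed acetal exchange with methanol removes all four MOM groups; the aryl methyl ether, the prenyl alkene and the trans (2R,3R) stereocentres are stable under these mild conditions.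

**Compound list**
1 | resorcinol (benzene-1,3-diol) | Oc1cccc(O)c1 | starting material
2 | 1,3-bis(methoxymethoxy)benzene | COCOc1cccc(OCOC)c1 | intermediate
3 | prenyl bromide (1-bromo-3-methylbut-2-ene) | CC(C)=CCBr | starting material
4 | [2,6-bis(methoxymethoxy)phenyl]lithium | [Li]c1c(OCOC)cccc1OCOC | intermediate
5 | 1,3-bis(methoxymethoxy)-2-(3-methylbut-2-en-1-yl)benzene | COCOc1cccc(OCOC)c1CC=C(C)C | intermediate
6 | 2-[3,5-bis(methoxymethoxy)-4-(3-methylbut-2-en-1-yl)phenyl]-4,4,5,5-tetramethyl-1,3,2-dioxaborolane | COCOc1cc(B2OC(C)(C)C(C)(C)O2)cc(OCOC)c1CC=C(C)C | intermediate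
7 | 3,5-bis(methoxymethoxy)-4-(3-methylbut-2-en-1-yl)phenol | COCOc1cc(O)cc(OCOC)c1CC=C(C)C | intermediate
8 | 6-hydroxy-2,4-bis(methoxymethoxy)-3-(3-methylbut-2-en-1-yl)benzaldehyde | O=Cc1c(O)cc(OCOC)c(CC=C(C)C)c1OCOC | intermediate
9 | 2-hydroxy-1-[6-hydroxy-2,4-bis(methoxymethoxy)-3-(3-methylbut-2-en-1-yl)phenyl]ethan-1-one | O=C(CO)c1c(O)cc(OCOC)c(CC=C(C)C)c1OCOC | intermediate
10 | catechol (benzene-1,2-diol) | Oc1ccccc1O | starting material
11 | 1,2-bis(methoxymethoxy)benzene | COCOc1ccccc1OCOC | intermediate
12 | [2,3-bis(methoxymethoxy)phenyl]lithium | [Li]c1cccc(OCOC)c1OCOC | intermediate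
13 | dimethyl [2,3-bis(methoxymethoxy)phenyl]boronate | COB(OC)c1cccc(OCOC)c1OCOC | intermediate
14 | sodium 2,3-bis(methoxymethoxy)phenolate | [Na+].[O-]c1cccc(OCOC)c1OCOC | intermediate
15 | 1-methoxy-2,3-bis(methoxymethoxy)benzene | COc1cccc(OCOC)c1OCOC | intermediate
16 | 2-[3-methoxy-4,5-bis(methoxymethoxy)phenyl]-4,4,5,5-tetramethyl-1,3,2-dioxaborolane | COc1cc(B2OC(C)(C)C(C)(C)O2)cc(OCOC)c1OCOC | intermediate
17 | 2-{chloro[3-methoxy-4,5-bis(methoxymethoxy)phenyl]methyl}-4,4,5,5-tetramethyl-1,3,2-dioxaborolane (racemic) | COc1cc(C(Cl)B2OC(C)(C)C(C)(C)O2)cc(OCOC)c1OCOC | intermediate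
18 | 3-methoxy-4,5-bis(methoxymethoxy)benzaldehyde | COc1cc(C=O)cc(OCOC)c1OCOC | intermediate
19 | 2-[3-methoxy-4,5-bis(methoxymethoxy)phenyl]-6,8-bis(methoxymethoxy)-7-(3-methylbut-2-en-1-yl)-1,3-benzodioxepin-5(4H)-one (racemic at C2) | O=C1COC(c2cc(OC)c(OCOC)c(OCOC)c2)Oc2cc(OCOC)c(CC=C(C)C)c(OCOC)c21 | intermediate
20 | (2R,3R)-3-hydroxy-2-[3-methoxy-4,5-bis(methoxymethoxy)phenyl]-5,7-bis(methoxymethoxy)-6-(3-methylbut-2-en-1-yl)-2,3-dihydro-4H-chromen-4-one | COc1cc([C@H]2Oc3cc(OCOC)c(CC=C(C)C)c(OCOC)c3C(=O)[C@@H]2O)cc(OCOC)c1OCOC | intermediate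
21 | (2R,3R)-2-(3,4-dihydroxy-5-methoxyphenyl)-3,5,7-trihydroxy-6-(3-methylbut-2-en-1-yl)-2,3-dihydro-4H-chromen-4-one | COc1cc([C@H]2Oc3cc(O)c(CC=C(C)C)c(O)c3C(=O)[C@@H]2O)cc(O)c1O | target

**Step count and risks**
Total step count: 12. Longest linear sequence: 8 steps (steps 1–5, then 10–12).

The three steps most likely to fail:

Step 11, the new ring contraction. The acetal may ionise mainly at the aryl oxygen (unproductive), the enediol may form too slowly, the cation may alkylate another electron-rich ring, or the enantioselectivity may be low. The fallback uses known chemistry, sets out from 9 and 18 and comes back at 20. A direct syn-selective asymmetric aldol addition of the α-hydroxy ketone 9 to aldehyde 18 is run with the dinuclear zinc catalyst made from Et2Zn (one extra equivalent for the phenol) and the ProPhenol ligand 2,6-bis{[2-(hydroxydiphenylmethyl)pyrrolidin-1-yl]methyl}-4-methylphenol, using the ligand antipode that delivers the (2R,3S) diol. This gives the syn-diol (2R,3S)-2,3-dihydroxy-1-[6-hydroxy-2,4-bis(methoxymethoxy)-3-(3-methylbut-2-en-1-yl)phenyl]-3-[3-methoxy-4,5-bis(methoxymethoxy)phenyl]propan-1-one F1. An intramolecular Mitsunobu etherification (PPh3, diisopropyl azodicarboxylate, THF, 0 °C) then lets the phenol displace the activated benzylic hydroxyl with inversion and closes ring C to give 20.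

Step 5, the carbene-catalysed hydroxymethylation. The aldehyde is electron-rich, flanked by two ortho substituents and carries a free phenol, so the Breslow intermediate may form too slowly. The fallback sets out from 8 and comes back at 9. MeMgBr (2.2 equiv, THF, 0 °C) adds to the aldehyde to give 2-(1-hydroxyethyl)-3,5-bis(methoxymethoxy)-4-(3-methylbut-2-en-1-yl)phenol F2. MnO2 in CH2Cl2 oxidises the benzylic alcohol to 1-[6-hydroxy-2,4-bis(methoxymethoxy)-3-(3-methylbut-2-en-1-yl)phenyl]ethan-1-one F3. The dianion of F3 (LiN(SiMe3)2, 2.2 equiv, THF, −78 °C) is hydroxylated at the methyl carbon with 2-(phenylsulfonyl)-3-phenyloxaziridine to give 9.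

Step 10, the seven-membered acetal. The phenol is hydrogen-bonded to the ketone and the aldehyde is electron-rich, so the equilibrium may lie on the side of the components. The fallback sets out from 9 and comes back at 19. Both hydroxyl groups of 9 are silylated (Me3SiCl, Et3N, CH2Cl2) to give 1-[2,4-bis(methoxymethoxy)-3-(3-methylbut-2-en-1-yl)-6-(trimethylsilyloxy)phenyl]-2-(trimethylsilyloxy)ethan-1-one F4. F4 is then condensed with aldehyde 18 under kinetic silyl-transfer acetalisation (Me3SiOTf, 2 mol %, CH2Cl2, −78 °C, pyridine quench), which is driven irreversibly and avoids free acid at room temperature, to give 19.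

Further compounds
F1 | step 11 | (2R,3S)-2,3-dihydroxy-1-[6-hydroxy-2,4-bis(methoxymethoxy)-3-(3-methylbut-2-en-1-yl)phenyl]-3-[3-methoxy-4,5-bis(methoxymethoxy)phenyl]propan-1-one | O=C([C@H](O)[C@@H](O)c1cc(OC)c(OCOC)c(OCOC)c1)c1c(O)cc(OCOC)c(CC=C(C)C)c1OCOC
F2 | step 5 | 2-(1-hydroxyethyl)-3,5-bis(methoxymethoxy)-4-(3-methylbut-2-en-1-yl)phenol (racemic) | CC(O)c1c(O)cc(OCOC)c(CC=C(C)C)c1OCOC
F3 | step 5 | 1-[6-hydroxy-2,4-bis(methoxymethoxy)-3-(3-methylbut-2-en-1-yl)phenyl]ethan-1-one | CC(=O)c1c(O)cc(OCOC)c(CC=C(C)C)c1OCOC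
F4 | step 10 | 1-[2,4-bis(methoxymethoxy)-3-(3-methylbut-2-en-1-yl)-6-(trimethylsilyloxy)phenyl]-2-(trimethylsilyloxy)ethan-1-one | O=C(CO[Si](C)(C)C)c1c(O[Si](C)(C)C)cc(OCOC)c(CC=C(C)C)c1OCOC
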